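**Strategy.** The oxepan-2-one ring is disconnected at C1–C15 and O–C12. In one flask a malonate is added enantioselectively to an enal whose β-carbon is C1, and one tert-butyl ester carbonyl then opens a cis-11,12-epoxide at C12 (7-exo, inversion): a formal (3+4) annulation that sets C1 and C12 and frees the C11 hydroxyl. It exploits the 1,4-relationship of C1 and C12 in the seven-membered lactone and the vicinal C11–OH/C12–O pair. The precursor is an acyclic (E)-enal carrying a nerol-derived vinyl epoxide. The 14-membered carbocycle is closed later by metathesis; the spare ester is finally exchanged for the exocyclic methylene.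

Key step: step 6

Remark: locants C1–C17 are cembrane locants of the target (C1 = ring CH bearing C15; C3–C4 epoxide; C7 OAc; C8 tertiary OH; C11 secondary OH; C12 lactone O; C16 lactone C=O; C17 exocyclic CH2). The target is (1R,3S,4S,7R,8S,11R,12R). C15 is carried as an inconsequential epimer mixture until step 19.

**Step 1**
Reactants: 1 nerol
Product: 2 (2R,3S)-2,3-epoxynerol
Conditions: Ti(OiPr)4 (10 mol%), D-(−)-diisopropyl tartrate (12 mol%), t-BuOOH, 4 Å MS, CH2Cl2, −20 °C
Reagents that add atoms: tert-butyl hydroperoxide CC(C)(C)OO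
Why: Sharpless asymmetric epoxidation touches only the allylic-alcohol alkene, and the D-tartrate ligand delivers oxygen to the face that gives the (2R,3S) cis-epoxide, fixing C11 and (before inversion) C12.

**Step 2**
Reactants: 2 (2R,3S)-2,3-epoxynerol
Product: 3 (2S,3S)-3-methyl-3-(4-methylpent-3-en-1-yl)oxirane-2-carbaldehyde
Conditions: DMP, pyridine, CH2Cl2, 0 °C to rt
Reagents that add atoms: none
Why: Periodinane oxidation of the primary alcohol should give the epoxy aldehyde without touching the epoxide, whose α-centre cannot epimerise.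

**Step 3**
Reactants: 3 (2S,3S)-3-methyl-3-(4-methylpent-3-en-1-yl)oxirane-2-carbaldehyde
Product: 4 (2S,3R)-3-ethenyl-2-methyl-2-(4-methylpent-3-en-1-yl)oxirane
Conditions: Ph3PCH3Br, KN(SiMe3)2, THF, −78 to 0 °C
Reagents that add atoms: methyltriphenylphosphonium bromide C[P+](c1ccccc1)(c1ccccc1)c1ccccc1.[Br-]
Why: Wittig methylenation installs the vinyl group needed later for ring-closing metathesis and leaves both epoxide centres untouched.

**Step 4**
Reactants: 4 (2S,3R)-3-ethenyl-2-methyl-2-(4-methylpent-3-en-1-yl)oxirane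
Product: 5 3-[(2S,3R)-3-ethenyl-2-methyloxiran-2-yl]propanal
Conditions: O3, pyridine, CH2Cl2, −78 °C (indicator dye end point); then PPh3
Reagents that add atoms: ozone [O-][O+]=O
Why: Ozonolysis should cleave the electron-rich trisubstituted alkene much faster than the vinyl group, which is deactivated by the allylic epoxide oxygen.

**Step 5**
Reactants: 5 3-[(2S,3R)-3-ethenyl-2-methyloxiran-2-yl]propanal
Product: 6 (2E)-5-[(2S,3R)-3-ethenyl-2-methyloxiran-2-yl]pent-2-enal
Conditions: Ph3P=CHCHO, toluene, 70 °C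
Reagents that add atoms: (triphenylphosphoranylidene)acetaldehyde O=CC=P(c1ccccc1)(c1ccccc1)c1ccccc1
Why: Wittig olefination with a stabilised ylide should give the (E)-enal, which places C1 at the β-position of the acceptor.

**Step 6**
Reactants: 6 (2E)-5-[(2S,3R)-3-ethenyl-2-methyloxiran-2-yl]pent-2-enal; 7 di-tert-butyl malonate
Product: 9 tert-butyl (4R,7R)-7-[(1R)-1-hydroxyprop-2-en-1-yl]-7-methyl-2-oxo-4-(2-oxoethyl)oxepane-3-carboxylate, via Michael adduct 8 (not isolated)
Conditions: (S)-α,α-diphenylprolinol trimethylsilyl ether (10 mol%), PhCO2H (10 mol%), EtOH, 0 °C to rt; evaporate; then BF3·OEt2 (1.5 equiv), CH2Cl2, −78 to −30 °C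
Reagents that add atoms: none
Why: The amine converts enal 6 into an iminium ion and the malonate adds to C1 from the face not shielded by the diaryl(silyloxy)methyl group, giving (1R)-8; BF3 then activates the epoxide, the carbonyl oxygen of one tert-butyl ester attacks C12 anti to the breaking C–O bond, and the dialkoxycarbenium ion loses isobutene to leave the lactone. The closest known reaction types are the amine-catalysed Michael addition of malonates to enals and the Lewis-acid opening of epoxides terminated by a tert-butyl ester or carbonate. The oxepanone closes 7-exo-tet. C1 is set by the catalyst, C12 by stereospecific inversion of the epoxide from step 1, and C11 keeps its epoxide oxygen, so the (11R,12R) pair follows from the Z geometry of nerol. The step needs attack at tertiary C12 in preference to allylic C11 (8-endo) or the vinyl terminus (SN2′), which the exo ring size, the cation-stabilising tertiary centre and the low temperature should secure.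

**Step 7**
Reactants: 9 tert-butyl (4R,7R)-7-[(1R)-1-hydroxyprop-2-en-1-yl]-7-methyl-2-oxo-4-(2-oxoethyl)oxepane-3-carboxylate
Product: 10 tert-butyl (4R,7R)-7-methyl-2-oxo-4-(2-oxoethyl)-7-{(1R)-1-[(triethylsilyl)oxy]prop-2-en-1-yl}oxepane-3-carboxylate
Conditions: Et3SiCl, imidazole, DMF, rt
Reagents that add atoms: chlorotriethylsilane CC[Si](Cl)(CC)CC
Why: Silylation masks the C11 allylic alcohol against the bromophosphonium species of the next step.

**Step 8**
Reactants: 10 tert-butyl (4R,7R)-7-methyl-2-oxo-4-(2-oxoethyl)-7-{(1R)-1-[(triethylsilyl)oxy]prop-2-en-1-yl}oxepane-3-carboxylate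
Product: 11 tert-butyl (4R,7R)-4-(3,3-dibromoprop-2-en-1-yl)-7-methyl-2-oxo-7-{(1R)-1-[(triethylsilyl)oxy]prop-2-en-1-yl}oxepane-3-carboxylate
Conditions: CBr4, PPh3, Zn, CH2Cl2, rt; then 10, 0 °C
Reagents that add atoms: carbon tetrabromide BrC(Br)(Br)Br
Why: The dibromo-olefination stage of the Corey–Fuchs reaction turns C3 into a 1,1-dibromoalkene (new carbon = C4), the handle for stereodefined assembly of the trisubstituted alkene.

**Step 9**
Reactants: 12 methacrolein; 13 vinylmagnesium bromide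
Product: 14 rac-2-methylpenta-1,4-dien-3-ol
Conditions: CH2=CHMgBr, THF, −78 to 0 °C; aq. NH4Cl
Reagents that add atoms: none
Why: Grignard 1,2-addition gives the racemic bis-allylic alcohol that carries C5–C9 and the C19 methyl.

**Step 10**
Reactants: 14 rac-2-methylpenta-1,4-dien-3-ol
Product: 15 (1R)-1-[(2S)-2-methyloxiran-2-yl]prop-2-en-1-ol
Conditions: Ti(OiPr)4, D-(−)-diisopropyl tartrate, t-BuOOH (0.55 equiv), 4 Å MS, CH2Cl2, −20 °C
Reagents that add atoms: tert-butyl hydroperoxide CC(C)(C)OO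
Why: In this Sharpless kinetic resolution the (R)-carbinol should be epoxidised fast at the more nucleophilic isopropenyl group to the erythro epoxy alcohol, which sets C7 and C8 together, while the (S)-alcohol is left behind.

**Step 11**
Reactants: 15 (1R)-1-[(2S)-2-methyloxiran-2-yl]prop-2-en-1-ol
Product: 17 (3R)-3-[(2S)-2-methyloxiran-2-yl]propane-1,3-diol, via alkylborane 16 (not isolated)
Conditions: 9-BBN, THF, 0 °C to rt; then 30% H2O2, aq. NaOAc, 0 °C
Reagents that add atoms: hydrogen peroxide OO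
Why: Hydroboration–oxidation of the only alkene is anti-Markovnikov and functionalises C5 before the second vinyl group exists, so no site selectivity is needed, and buffered oxidation spares the epoxide.

**Step 12**
Reactants: 17 (3R)-3-[(2S)-2-methyloxiran-2-yl]propane-1,3-diol
Product: 18 (3R,4S)-4-methylhex-5-ene-1,3,4-triol
Conditions: Me3SI, n-BuLi (excess), THF, −10 °C to rt
Reagents that add atoms: trimethylsulfonium iodide C[S+](C)C.[I-]
Why: The sulfonium ylide opens the terminal epoxide at CH2 and the betaine eliminates dimethyl sulfide, a one-carbon homologation of an epoxide to an allylic alcohol that leaves the C8–O bond and its configuration intact.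

**Step 13**
Reactants: 18 (3R,4S)-4-methylhex-5-ene-1,3,4-triol
Product: 19 (3R,4S)-1-iodo-4-methylhex-5-ene-3,4-diol
Conditions: I2, PPh3, imidazole, THF–MeCN, 0 °C
Reagents that add atoms: iodine II
Why: Appel-type iodination is selective for the primary hydroxyl over the secondary and tertiary ones.

**Step 14**
Reactants: 19 (3R,4S)-1-iodo-4-methylhex-5-ene-3,4-diol
Product: 20 (3R,4S)-4-hydroxy-1-iodo-4-methylhex-5-en-3-yl acetate
Conditions: Ac2O, pyridine, DMAP (cat.), CH2Cl2, 0 °C
Reagents that add atoms: acetic anhydride CC(=O)OC(C)=O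
Why: Acylation takes the secondary C7 hydroxyl and leaves the tertiary C8 hydroxyl free, so the acetate is placed before the C11 hydroxyl is ever present in the same molecule.

**Step 15**
Reactants: 20 (3R,4S)-4-hydroxy-1-iodo-4-methylhex-5-en-3-yl acetate; 11 tert-butyl (4R,7R)-4-(3,3-dibromoprop-2-en-1-yl)-7-methyl-2-oxo-7-{(1R)-1-[(triethylsilyl)oxy]prop-2-en-1-yl}oxepane-3-carboxylate
Product: 23 tert-butyl (4R,7R)-4-[(2E,6R,7S)-6-acetoxy-7-hydroxy-3,7-dimethylnona-2,8-dien-1-yl]-7-methyl-2-oxo-7-{(1R)-1-[(triethylsilyl)oxy]prop-2-en-1-yl}oxepane-3-carboxylate, via alkylzinc iodide 21 (not isolated), via bromoalkene 22 (not isolated)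
Conditions: 20, Zn (activated), LiCl, THF, 35 °C; then 11, PdCl2(DPEphos) (5 mol%), THF, 0 °C to rt; then MeZnCl, Pd(t-Bu3P)2 (5 mol%), rt
Reagents that add atoms: methylzinc chloride C[Zn]Cl
Why: In this sequential Negishi coupling the alkylzinc should replace the less hindered bromide trans to the C2 substituent and the methylation under the bulky phosphine proceeds with retention, so the (3E) alkene with the C18 methyl is formed stereospecifically.

**Step 16**
Reactants: 23 tert-butyl (4R,7R)-4-[(2E,6R,7S)-6-acetoxy-7-hydroxy-3,7-dimethylnona-2,8-dien-1-yl]-7-methyl-2-oxo-7-{(1R)-1-[(triethylsilyl)oxy]prop-2-en-1-yl}oxepane-3-carboxylate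
Product: 24 tert-butyl (1R,3E,7R,8S,11R,12R)-7-acetoxy-8-hydroxy-11-(triethylsilyloxy)cembra-3,9-dien-16,12-olide-15-carboxylate
Conditions: second-generation Grubbs catalyst RuCl2(=CHPh)(H2IMes)(PCy3) (10 mol%), CH2Cl2 (1 mM), 40 °C
Reagents that add atoms: none
Why: Ring-closing metathesis of the two monosubstituted olefins closes the 14-membered carbocycle at C9=C10 while the trisubstituted alkene is inert, and the geometry of the new alkene is irrelevant because it is reduced next.

**Step 17**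
Reactants: 24 tert-butyl (1R,3E,7R,8S,11R,12R)-7-acetoxy-8-hydroxy-11-(triethylsilyloxy)cembra-3,9-dien-16,12-olide-15-carboxylate
Product: 25 tert-butyl (1R,3E,7R,8S,11R,12R)-7-acetoxy-8-hydroxy-11-(triethylsilyloxy)cembr-3-en-16,12-olide-15-carboxylate
Conditions: 2-nitrobenzenesulfonyl hydrazide, Et3N, CH2Cl2, rt
Reagents that add atoms: none
Why: Diimide reduction should saturate the 1,2-disubstituted C9=C10 alkene chemoselectively, since the trisubstituted C3=C4 alkene reacts far more slowly and no allylic C–O hydrogenolysis can occur.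

**Step 18**
Reactants: 25 tert-butyl (1R,3E,7R,8S,11R,12R)-7-acetoxy-8-hydroxy-11-(triethylsilyloxy)cembr-3-en-16,12-olide-15-carboxylate
Product: 26 (1R,3E,7R,8S,11R,12R)-7-acetoxy-8,11-dihydroxycembr-3-en-16,12-olide-15-carboxylic acid
Conditions: CF3CO2H–CH2Cl2 (1:4), 0 °C
Reagents that add atoms: none
Why: Acidolysis removes the tert-butyl ester (E1 loss of isobutene) and the triethylsilyl ether in one operation, and the acetate and lactone are stable to it.

**Step 19**
Reactants: 26 (1R,3E,7R,8S,11R,12R)-7-acetoxy-8,11-dihydroxycembr-3-en-16,12-olide-15-carboxylic acid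
Product: 27 (1R,3E,7R,8S,11R,12R)-7-acetoxy-8,11-dihydroxycembra-3,15(17)-dien-16,12-olide
Conditions: 37% aq. HCHO, Et2NH, THF, rt; then NaOAc, AcOH, 50 °C
Reagents that add atoms: formaldehyde C=O
Why: In this decarboxylative Mannich methylenation the malonic half-acid adds to the iminium ion and the β-amino acid loses CO2 and diethylamine, which leaves the exocyclic C15=C17 alkene and removes the C15 stereocentre.

**Step 20**
Reactants: 27 (1R,3E,7R,8S,11R,12R)-7-acetoxy-8,11-dihydroxycembra-3,15(17)-dien-16,12-olide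
Product: 28 (1R,3S,4S,7R,8S,11R,12R)-7-acetoxy-3,4-epoxy-8,11-dihydroxycembr-15(17)-en-16,12-olide
Conditions: enantiomer of the fructose-derived Shi ketone (from L-sorbose, 0.3 equiv), Oxone (2KHSO5·KHSO4·K2SO4), K2CO3, n-Bu4NHSO4, MeCN–CH2(OMe)2–aq. Na2B4O7, 0 °C
Reagents that add atoms: potassium peroxymonosulfate [K+].[O-]S(=O)(=O)OO
Why: In the Shi epoxidation the chiral dioxirane attacks the only electron-rich alkene through a spiro transition state and the ketone enantiomer is chosen to give (3S,4S) under reagent control, while the electron-poor methylene lactone is not oxidised.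

**Compound list**

1 | nerol, (2Z)-3,7-dimethylocta-2,6-dien-1-ol | CC(C)=CCC/C(C)=C\CO | starting material
2 | (2R,3S)-2,3-epoxynerol | OC[C@H]1O[C@@]1(C)CCC=C(C)C | intermediate
3 | (2S,3S)-3-methyl-3-(4-methylpent-3-en-1-yl)oxirane-2-carbaldehyde | O=C[C@H]1O[C@@]1(C)CCC=C(C)C | intermediate
4 | (2S,3R)-3-ethenyl-2-methyl-2-(4-methylpent-3-en-1-yl)oxirane | C=C[C@H]1O[C@@]1(C)CCC=C(C)C | intermediate
5 | 3-[(2S,3R)-3-ethenyl-2-methyloxiran-2-yl]propanal | C=C[C@H]1O[C@@]1(C)CCC=O | intermediate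
6 | (2E)-5-[(2S,3R)-3-ethenyl-2-methyloxiran-2-yl]pent-2-enal | C=C[C@H]1O[C@@]1(C)CC/C=C/C=O | intermediate
7 | di-tert-butyl malonate | CC(C)(C)OC(=O)CC(=O)OC(C)(C)C | starting material
8 | di-tert-butyl 2-{(3R)-1-[(2S,3R)-3-ethenyl-2-methyloxiran-2-yl]-5-oxopentan-3-yl}propanedioate (Michael adduct) | C=C[C@H]1O[C@@]1(C)CC[C@@H](C(C(=O)OC(C)(C)C)C(=O)OC(C)(C)C)CC=O | intermediate
9 | tert-butyl (4R,7R)-7-[(1R)-1-hydroxyprop-2-en-1-yl]-7-methyl-2-oxo-4-(2-oxoethyl)oxepane-3-carboxylate | O=CC[C@H]1CC[C@](C)([C@H](O)C=C)OC(=O)C1C(=O)OC(C)(C)C | intermediate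
10 | tert-butyl (4R,7R)-7-methyl-2-oxo-4-(2-oxoethyl)-7-{(1R)-1-[(triethylsilyl)oxy]prop-2-en-1-yl}oxepane-3-carboxylate | O=CC[C@H]1CC[C@](C)([C@H](O[Si](CC)(CC)CC)C=C)OC(=O)C1C(=O)OC(C)(C)C | intermediate
11 | tert-butyl (4R,7R)-4-(3,3-dibromoprop-2-en-1-yl)-7-methyl-2-oxo-7-{(1R)-1-[(triethylsilyl)oxy]prop-2-en-1-yl}oxepane-3-carboxylate | BrC(Br)=CC[C@H]1CC[C@](C)([C@H](O[Si](CC)(CC)CC)C=C)OC(=O)C1C(=O)OC(C)(C)C | intermediate
12 | methacrolein | CC(=C)C=O | starting material
13 | vinylmagnesium bromide | C=C[Mg]Br | starting material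
14 | rac-2-methylpenta-1,4-dien-3-ol | C=CC(O)C(C)=C | intermediate
15 | (1R)-1-[(2S)-2-methyloxiran-2-yl]prop-2-en-1-ol | C=C[C@@H](O)[C@@]1(C)OC1 | intermediate
16 | (1R)-3-(9-borabicyclo[3.3.1]nonan-9-yl)-1-[(2S)-2-methyloxiran-2-yl]propan-1-ol (alkylborane) | O[C@H](CCB1C2CCCC1CCC2)[C@@]1(C)OC1 | intermediate
17 | (3R)-3-[(2S)-2-methyloxiran-2-yl]propane-1,3-diol | OCC[C@@H](O)[C@@]1(C)OC1 | intermediate
18 | (3R,4S)-4-methylhex-5-ene-1,3,4-triol | OCC[C@@H](O)[C@@](C)(O)C=C | intermediate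
19 | (3R,4S)-1-iodo-4-methylhex-5-ene-3,4-diol | ICC[C@@H](O)[C@@](C)(O)C=C | intermediate
20 | (3R,4S)-4-hydroxy-1-iodo-4-methylhex-5-en-3-yl acetate | ICC[C@@H](OC(C)=O)[C@@](C)(O)C=C | intermediate
21 | [(3R,4S)-3-acetoxy-4-hydroxy-4-methylhex-5-en-1-yl]zinc iodide (alkylzinc iodide) | I[Zn]CC[C@@H](OC(C)=O)[C@@](C)(O)C=C | intermediate
22 | tert-butyl (4R,7R)-4-[(2Z,6R,7S)-6-acetoxy-3-bromo-7-hydroxy-7-methylnona-2,8-dien-1-yl]-7-methyl-2-oxo-7-{(1R)-1-[(triethylsilyl)oxy]prop-2-en-1-yl}oxepane-3-carboxylate (bromoalkene) | C=C[C@](C)(O)[C@H](OC(C)=O)CC/C(Br)=C/C[C@H]1CC[C@](C)([C@H](O[Si](CC)(CC)CC)C=C)OC(=O)C1C(=O)OC(C)(C)C | intermediate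
23 | tert-butyl (4R,7R)-4-[(2E,6R,7S)-6-acetoxy-7-hydroxy-3,7-dimethylnona-2,8-dien-1-yl]-7-methyl-2-oxo-7-{(1R)-1-[(triethylsilyl)oxy]prop-2-en-1-yl}oxepane-3-carboxylate | C=C[C@](C)(O)[C@H](OC(C)=O)CC/C(C)=C/C[C@H]1CC[C@](C)([C@H](O[Si](CC)(CC)CC)C=C)OC(=O)C1C(=O)OC(C)(C)C | intermediate
24 | tert-butyl (1R,3E,7R,8S,11R,12R)-7-acetoxy-8-hydroxy-11-(triethylsilyloxy)cembra-3,9-dien-16,12-olide-15-carboxylate | CC(C)(C)OC(=O)C1C(=O)O[C@]2(C)CC[C@@H]1C/C=C(C)/CC[C@@H](OC(C)=O)[C@@](C)(O)C=C[C@H]2O[Si](CC)(CC)CC | intermediate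
25 | tert-butyl (1R,3E,7R,8S,11R,12R)-7-acetoxy-8-hydroxy-11-(triethylsilyloxy)cembr-3-en-16,12-olide-15-carboxylate | CC(C)(C)OC(=O)C1C(=O)O[C@]2(C)CC[C@@H]1C/C=C(C)/CC[C@@H](OC(C)=O)[C@@](C)(O)CC[C@H]2O[Si](CC)(CC)CC | intermediate
26 | (1R,3E,7R,8S,11R,12R)-7-acetoxy-8,11-dihydroxycembr-3-en-16,12-olide-15-carboxylic acid | OC(=O)C1C(=O)O[C@]2(C)CC[C@@H]1C/C=C(C)/CC[C@@H](OC(C)=O)[C@@](C)(O)CC[C@H]2O | intermediate
27 | (1R,3E,7R,8S,11R,12R)-7-acetoxy-8,11-dihydroxycembra-3,15(17)-dien-16,12-olide | C=C1C(=O)O[C@]2(C)CC[C@@H]1C/C=C(C)/CC[C@@H](OC(C)=O)[C@@](C)(O)CC[C@H]2O | intermediate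
28 | (1R,3S,4S,7R,8S,11R,12R)-7-acetoxy-3,4-epoxy-8,11-dihydroxycembr-15(17)-en-16,12-olide | C=C1C(=O)O[C@]2(C)CC[C@@H]1C[C@@H]1O[C@@]1(C)CC[C@@H](OC(C)=O)[C@@](C)(O)CC[C@H]2O | target

**Totals.** Total step count: 20. Longest linear sequence: 14 steps (steps 1–8, then 15–20); the second branch (steps 9–14) joins at step 15.

**Steps most likely to fail**

Step 6 (key step). The bulky malonate may add too slowly to the iminium ion, so that self-condensation of the enal through its dienamine takes over. In the second stage, ionisation of the vinyl epoxide at the allylic C11–O bond (1,2-shift or SN2′ capture) may outrun closure of the seven-membered ring. The fallback separates the two bond formations and closes the lactone from a free acid by intramolecular proton relay instead of Lewis-acid ester participation. It sets out from 6: the same amine catalyst with the more acidic bis(2,2,2-trichloroethyl) malonate should give bis(2,2,2-trichloroethyl) 2-{(3R)-1-[(2S,3R)-3-ethenyl-2-methyloxiran-2-yl]-5-oxopentan-3-yl}propanedioate F1. Zinc dust in AcOH–THF should unmask 2-{(3R)-1-[(2S,3R)-3-ethenyl-2-methyloxiran-2-yl]-5-oxopentan-3-yl}propanedioic acid F2, which with catalytic pyridinium tosylate in CH2Cl2 should close 7-exo to (4R,7R)-7-[(1R)-1-hydroxyprop-2-en-1-yl]-7-methyl-2-oxo-4-(2-oxoethyl)oxepane-3-carboxylic acid F3. Chemoselective esterification of the acid with O-tert-butyl-N,N′-diisopropylisourea comes back to the route at 9.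

Step 16. Initiation at the two hindered allylic olefins (quaternary C8 and silyloxy-bearing C11) may be slow, so that intermolecular metathesis and catalyst decomposition outrun ring closure. The fallback moves the desilylation forward and closes the ring on the unprotected bis(allylic alcohol), where both hydroxyls can assist the ruthenium carbene. It sets out from 23: HF·pyridine–pyridine in THF should give tert-butyl (4R,7R)-4-[(2E,6R,7S)-6-acetoxy-7-hydroxy-3,7-dimethylnona-2,8-dien-1-yl]-7-[(1R)-1-hydroxyprop-2-en-1-yl]-7-methyl-2-oxooxepane-3-carboxylate F4. Ring closure with the second-generation Hoveyda–Grubbs catalyst RuCl2(=CH-C6H4-2-OiPr)(H2IMes) should give tert-butyl (1R,3E,7R,8S,11R,12R)-7-acetoxy-8,11-dihydroxycembra-3,9-dien-16,12-olide-15-carboxylate F5. Diimide reduction should give tert-butyl (1R,3E,7R,8S,11R,12R)-7-acetoxy-8,11-dihydroxycembr-3-en-16,12-olide-15-carboxylate F6, and acidolysis of the tert-butyl ester comes back to the route at 26.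

Step 4. Ozone may also attack the vinyl group before the trisubstituted alkene is fully consumed, so that over-oxidation to a dialdehyde cannot be stopped cleanly. The fallback changes the order of events so that ozone meets only one alkene. It sets out from 2: ozonolysis (then PPh3) should give 3-[(2S,3R)-3-(hydroxymethyl)-2-methyloxiran-2-yl]propanal F7. Wittig olefination with Ph3P=CHCHO should give (2E)-5-[(2S,3R)-3-(hydroxymethyl)-2-methyloxiran-2-yl]pent-2-enal F8, and periodinane oxidation (2S,3S)-3-methyl-3-[(3E)-5-oxopent-3-en-1-yl]oxirane-2-carbaldehyde F9. One equivalent of Ph3P=CH2 at −78 °C should methylenate the more electrophilic, non-conjugated epoxy aldehyde and come back to the route at 6.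

**Further compounds**

F1 | step 6 | bis(2,2,2-trichloroethyl) 2-{(3R)-1-[(2S,3R)-3-ethenyl-2-methyloxiran-2-yl]-5-oxopentan-3-yl}propanedioate | C=C[C@H]1O[C@@]1(C)CC[C@@H](C(C(=O)OCC(Cl)(Cl)Cl)C(=O)OCC(Cl)(Cl)Cl)CC=O
F2 | step 6 | 2-{(3R)-1-[(2S,3R)-3-ethenyl-2-methyloxiran-2-yl]-5-oxopentan-3-yl}propanedioic acid | C=C[C@H]1O[C@@]1(C)CC[C@@H](C(C(=O)O)C(=O)O)CC=O
F3 | step 6 | (4R,7R)-7-[(1R)-1-hydroxyprop-2-en-1-yl]-7-methyl-2-oxo-4-(2-oxoethyl)oxepane-3-carboxylic acid | O=CC[C@H]1CC[C@](C)([C@H](O)C=C)OC(=O)C1C(=O)O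
F4 | step 16 | tert-butyl (4R,7R)-4-[(2E,6R,7S)-6-acetoxy-7-hydroxy-3,7-dimethylnona-2,8-dien-1-yl]-7-[(1R)-1-hydroxyprop-2-en-1-yl]-7-methyl-2-oxooxepane-3-carboxylate | C=C[C@](C)(O)[C@H](OC(C)=O)CC/C(C)=C/C[C@H]1CC[C@](C)([C@H](O)C=C)OC(=O)C1C(=O)OC(C)(C)C
F5 | step 16 | tert-butyl (1R,3E,7R,8S,11R,12R)-7-acetoxy-8,11-dihydroxycembra-3,9-dien-16,12-olide-15-carboxylate | CC(C)(C)OC(=O)C1C(=O)O[C@]2(C)CC[C@@H]1C/C=C(C)/CC[C@@H](OC(C)=O)[C@@](C)(O)C=C[C@H]2O
F6 | step 16 | tert-butyl (1R,3E,7R,8S,11R,12R)-7-acetoxy-8,11-dihydroxycembr-3-en-16,12-olide-15-carboxylate | CC(C)(C)OC(=O)C1C(=O)O[C@]2(C)CC[C@@H]1C/C=C(C)/CC[C@@H](OC(C)=O)[C@@](C)(O)CC[C@H]2O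
F7 | step 4 | 3-[(2S,3R)-3-(hydroxymethyl)-2-methyloxiran-2-yl]propanal | OC[C@H]1O[C@@]1(C)CCC=O
F8 | step 4 | (2E)-5-[(2S,3R)-3-(hydroxymethyl)-2-methyloxiran-2-yl]pent-2-enal | OC[C@H]1O[C@@]1(C)CC/C=C/C=O
F9 | step 4 | (2S,3S)-3-methyl-3-[(3E)-5-oxopent-3-en-1-yl]oxirane-2-carbaldehyde | O=C[C@H]1O[C@@]1(C)CC/C=C/C=O
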